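The C ring is disconnected at C4–C4a. The C4 methylene, which links the C3 carbinol to the phloroglucinol A ring, comes from the terminal carbon of an oxirane; the nucleophile is either of the two equivalent A-ring carbons ortho to the O1–C2 aryl ether. One fluoroalcohol-promoted operation should form C4–C4a, close the pyran and release the 3-OH, leaving C2 and C3 untouched. The precursor is the threo (R,R) 3,5-bis(benzyloxy)phenyl ether of a B-ring aryl(oxiranyl)methanol that already carries the 4'-O-galloyl ester. It is reached by Grignard vinylation, Sharpless kinetic resolution and Mitsunobu inversion; esterification at O-3 and global hydrogenolysis finish the route.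

Key step: step 8

Assumption: 3,4,5-trihydroxybenzaldehyde (sold as the monohydrate), 3,4,5-tris(benzyloxy)benzoic acid and 3,5-bis(benzyloxy)phenol are taken as catalogue compounds; the last two are the perbenzyl ethers of gallic acid and phloroglucinol.

Step 1
Reactants: 1 3,4,5-trihydroxybenzaldehyde
Product: 2 3,4,5-tris(benzyloxy)benzaldehyde
Conditions: BnBr (3.3 equiv), K2CO3, DMF, 60 °C, N2
Reagents that add atoms: benzyl bromide, BrCc1ccccc1
Why: Threefold Williamson etherification of the phenoxides under carbonate base; the aldehyde has no α-hydrogen and is inert, and no stereocentre is involved.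

Step 2
Reactants: 2 3,4,5-tris(benzyloxy)benzaldehyde
Product: 3 3,5-bis(benzyloxy)-4-hydroxybenzaldehyde
Conditions: MgBr2·OEt2 (1.5 equiv), toluene–Et2O, 80 °C; then 1 M HCl
Reagents that add atoms: none
Why: Regioselective Lewis-acid ether cleavage, the benzyl counterpart of the selective 4-O-dealkylation of 3,4,5-trialkoxybenzaldehydes to syringaldehyde-type phenols: Mg(II) is chelated by the central oxygen and one neighbour, the twisted central benzyloxy group is the only one present in both chelates, and bromide removes its benzyl group to leave the phenoxide best stabilised by the para-formyl group.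

Step 3
Reactants: 4 3,4,5-tris(benzyloxy)benzoic acid
Product: 5 3,4,5-tris(benzyloxy)benzoyl chloride
Conditions: (COCl)2, cat. DMF, CH2Cl2, 0 °C → rt; concentrate
Reagents that add atoms: oxalyl chloride, O=C(Cl)C(=O)Cl
Why: Acid chloride formation through the catalytic Vilsmeier-type chloroiminium species; benzyl ethers are inert, and one batch of 5 serves steps 4 and 9.

Step 4
Reactants: 3 3,5-bis(benzyloxy)-4-hydroxybenzaldehyde; 5 3,4,5-tris(benzyloxy)benzoyl chloride
Product: 6 2,6-bis(benzyloxy)-4-formylphenyl 3,4,5-tris(benzyloxy)benzoate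
Conditions: Et3N, DMAP (10 mol%), CH2Cl2, 0 °C → rt
Reagents that add atoms: none
Why: DMAP-catalysed O-acylation (acylpyridinium transfer) of the only hydroxyl group, an acidic phenol para to the formyl group that Et3N deprotonates readily despite its two ortho substituents.

Step 5
Reactants: 6 2,6-bis(benzyloxy)-4-formylphenyl 3,4,5-tris(benzyloxy)benzoate; 7 vinylmagnesium bromide
Product: 8 (±)-2,6-bis(benzyloxy)-4-(1-hydroxyprop-2-en-1-yl)phenyl 3,4,5-tris(benzyloxy)benzoate
Conditions: 7 (1.1 equiv, slow addition), THF, −78 °C; sat. aq NH4Cl at −78 °C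
Reagents that add atoms: none
Why: Grignard 1,2-addition: at −78 °C the aldehyde is far more electrophilic than the hindered, electron-rich aryl benzoate, so one equivalent of 7 should add to the formyl group only; the new carbinol centre forms without control and 8 is racemic.

Step 6
Reactants: 8 (±)-2,6-bis(benzyloxy)-4-(1-hydroxyprop-2-en-1-yl)phenyl 3,4,5-tris(benzyloxy)benzoate
Product: 9 2,6-bis(benzyloxy)-4-{(S)-hydroxy[(R)-oxiran-2-yl]methyl}phenyl 3,4,5-tris(benzyloxy)benzoate (erythro)
Conditions: Ti(OiPr)4 (20 mol%), L-(+)-DIPT (24 mol%), t-BuOOH (0.45 equiv), 4 Å MS, CH2Cl2, −20 °C; aq tartaric acid work-up; unreacted (S)-8 removed by chromatography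
Reagents that add atoms: tert-butyl hydroperoxide, CC(C)(C)OO
Why: Sharpless kinetic resolution (Katsuki–Sharpless epoxidation of a secondary allylic alcohol): with L-(+)-DIPT the titanium–tartrate complex epoxidises the (R)-carbinol of 8 much faster than its enantiomer and delivers oxygen to the alkene face that gives the erythro product, so the catalyst selects the carbinol centre (S in 9 only because the oxiranyl carbon now outranks the aryl carbon) and sets the (R)-oxirane centre, while (S)-8 is left behind below 50% conversion.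

Step 7
Reactants: 9 2,6-bis(benzyloxy)-4-{(S)-hydroxy[(R)-oxiran-2-yl]methyl}phenyl 3,4,5-tris(benzyloxy)benzoate; 10 3,5-bis(benzyloxy)phenol
Product: 11 2,6-bis(benzyloxy)-4-{(R)-[3,5-bis(benzyloxy)phenoxy][(R)-oxiran-2-yl]methyl}phenyl 3,4,5-tris(benzyloxy)benzoate (threo)
Conditions: PPh3, DIAD, toluene, 0 °C → rt
Reagents that add atoms: none
Why: Mitsunobu etherification: the alkoxyphosphonium ion of the benzylic alcohol is displaced by the phenoxide of 10 in an SN2 step with inversion, turning the (S)-carbinol into the (R)-aryl ether (erythro to threo) with the oxirane centre untouched; the 4-acyloxy group keeps the benzylic carbon from ionising, so stereochemical leakage is not expected.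

Step 8
Reactants: 11 2,6-bis(benzyloxy)-4-{(R)-[3,5-bis(benzyloxy)phenoxy][(R)-oxiran-2-yl]methyl}phenyl 3,4,5-tris(benzyloxy)benzoate
Product: 12 2,6-bis(benzyloxy)-4-[(2R,3R)-5,7-bis(benzyloxy)-3-hydroxychroman-2-yl]phenyl 3,4,5-tris(benzyloxy)benzoate (5,7,3',5'-tetra-O-benzylepigallocatechin 4'-O-tri-O-benzylgallate)
Conditions: (CF3)2CHOH–CH2Cl2 (4:1), 0.02 M, 25 → 50 °C
Reagents that add atoms: none
Why: Hydrogen bonding from the fluoroalcohol polarises the oxirane, the electron-rich A ring attacks the unhindered terminal carbon through one of its two equivalent carbons ortho to the O1–C2 ether, and proton loss from the arenium ion restores aromaticity and leaves the former oxirane oxygen as the 3-OH. The closest known reaction type is the intramolecular Friedel–Crafts (epoxy–arene) cyclisation of aryl glycidyl ethers to chroman-3-ols under Lewis-acid or fluoroalcohol promotion. The pyran ring closes in the 6-endo mode with respect to the oxirane (C4–C4a bond); the 5-exo alternative at the internal carbon would have to use a more hindered, inductively deactivated secondary carbon and pass through a strained dihydrobenzofuran-forming transition state. No stereocentre is created: C2 and C3 are spectators, the C3–O bond is never broken, and the threo arrangement of 11 should be carried over into the 2,3-cis (2R,3R) chroman. The step needs regioselectivity (terminal versus internal oxirane carbon) and chemoselectivity (no ionisation at C2): the first rests on the primary electrophilic carbon and on the symmetry of the A-ring triether, whose carbon para to the ether oxygen is geometrically out of range; the second rests on the B ring, which its 4'-acyloxy group makes a poor cation-stabilising substituent, and on the absence of strong acid.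

Step 9
Reactants: 12 2,6-bis(benzyloxy)-4-[(2R,3R)-5,7-bis(benzyloxy)-3-hydroxychroman-2-yl]phenyl 3,4,5-tris(benzyloxy)benzoate; 5 3,4,5-tris(benzyloxy)benzoyl chloride
Product: 13 (2R,3R)-5,7,3',5'-tetra-O-benzylepigallocatechin 3,4'-bis-O-(3,4,5-tri-O-benzylgallate)
Conditions: Et3N, cat. DMAP, CH2Cl2, rt
Reagents that add atoms: none
Why: DMAP-catalysed esterification of the single free (axial) 3-hydroxyl with the acid chloride; the mild base should not epimerise C2, and with no other free hydroxyl present the 4'-ester cannot migrate.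

Step 10
Reactants: 13 (2R,3R)-5,7,3',5'-tetra-O-benzylepigallocatechin 3,4'-bis-O-(3,4,5-tri-O-benzylgallate)
Product: 14 (2R,3R)-epigallocatechin 3,4'-di-O-gallate
Conditions: H2 (1 atm), 20% Pd(OH)2/C, THF–MeOH (1:1), rt
Reagents that add atoms: none
Why: Heterogeneous palladium-catalysed hydrogenolysis should cleave all ten benzyl aryl ethers as toluene under neutral conditions, which spare the two gallate esters and the chroman C2–O1 bond and avoid base-induced migration of the 4'-O-galloyl group; no stereocentre is touched.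

Compound list
1 | 3,4,5-trihydroxybenzaldehyde | O=Cc1cc(O)c(O)c(O)c1 | starting material
2 | 3,4,5-tris(benzyloxy)benzaldehyde | O=Cc1cc(OCc2ccccc2)c(OCc2ccccc2)c(OCc2ccccc2)c1 | intermediate
3 | 3,5-bis(benzyloxy)-4-hydroxybenzaldehyde | O=Cc1cc(OCc2ccccc2)c(O)c(OCc2ccccc2)c1 | intermediate
4 | 3,4,5-tris(benzyloxy)benzoic acid | OC(=O)c1cc(OCc2ccccc2)c(OCc2ccccc2)c(OCc2ccccc2)c1 | starting material
5 | 3,4,5-tris(benzyloxy)benzoyl chloride | ClC(=O)c1cc(OCc2ccccc2)c(OCc2ccccc2)c(OCc2ccccc2)c1 | intermediate
6 | 2,6-bis(benzyloxy)-4-formylphenyl 3,4,5-tris(benzyloxy)benzoate | O=Cc1cc(OCc2ccccc2)c(OC(=O)c2cc(OCc3ccccc3)c(OCc3ccccc3)c(OCc3ccccc3)c2)c(OCc2ccccc2)c1 | intermediate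
7 | vinylmagnesium bromide | C=C[Mg]Br | starting material
8 | (±)-2,6-bis(benzyloxy)-4-(1-hydroxyprop-2-en-1-yl)phenyl 3,4,5-tris(benzyloxy)benzoate (racemic) | C=CC(O)c1cc(OCc2ccccc2)c(OC(=O)c2cc(OCc3ccccc3)c(OCc3ccccc3)c(OCc3ccccc3)c2)c(OCc2ccccc2)c1 | intermediate
9 | 2,6-bis(benzyloxy)-4-{(S)-hydroxy[(R)-oxiran-2-yl]methyl}phenyl 3,4,5-tris(benzyloxy)benzoate (erythro) | O=C(Oc1c(OCc2ccccc2)cc([C@@H]([C@H]3CO3)O)cc1OCc2ccccc2)c1cc(OCc2ccccc2)c(OCc2ccccc2)c(OCc2ccccc2)c1 | intermediate
10 | 3,5-bis(benzyloxy)phenol | Oc1cc(OCc2ccccc2)cc(OCc2ccccc2)c1 | starting material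
11 | 2,6-bis(benzyloxy)-4-{(R)-[3,5-bis(benzyloxy)phenoxy][(R)-oxiran-2-yl]methyl}phenyl 3,4,5-tris(benzyloxy)benzoate (threo) | O=C(Oc1c(OCc2ccccc2)cc([C@H]([C@H]3CO3)Oc3cc(OCc4ccccc4)cc(OCc4ccccc4)c3)cc1OCc2ccccc2)c1cc(OCc2ccccc2)c(OCc2ccccc2)c(OCc2ccccc2)c1 | intermediate
12 | 2,6-bis(benzyloxy)-4-[(2R,3R)-5,7-bis(benzyloxy)-3-hydroxychroman-2-yl]phenyl 3,4,5-tris(benzyloxy)benzoate | O=C(Oc1c(OCc2ccccc2)cc([C@H]2Oc3cc(OCc4ccccc4)cc(OCc4ccccc4)c3C[C@H]2O)cc1OCc2ccccc2)c1cc(OCc2ccccc2)c(OCc2ccccc2)c(OCc2ccccc2)c1 | intermediate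
13 | (2R,3R)-5,7,3',5'-tetra-O-benzylepigallocatechin 3,4'-bis-O-(3,4,5-tri-O-benzylgallate) | O=C(Oc1c(OCc2ccccc2)cc([C@H]2Oc3cc(OCc4ccccc4)cc(OCc4ccccc4)c3C[C@H]2OC(=O)c2cc(OCc3ccccc3)c(OCc3ccccc3)c(OCc3ccccc3)c2)cc1OCc2ccccc2)c1cc(OCc2ccccc2)c(OCc2ccccc2)c(OCc2ccccc2)c1 | intermediate
14 | (2R,3R)-epigallocatechin 3,4'-di-O-gallate | O=C(Oc1c(O)cc([C@H]2Oc3cc(O)cc(O)c3C[C@H]2OC(=O)c2cc(O)c(O)c(O)c2)cc1O)c1cc(O)c(O)c(O)c1 | target

Total step count: 10. Longest linear sequence: 9 steps (steps 1, 2, 4, 5, 6, 7, 8, 9 and 10; step 3 is a one-step side branch).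

Steps most likely to fail

First, step 8. The oxirane may be consumed by solvolysis or oligomerisation, or the benzylic C2–O bond may ionise, before the arene reaches the terminal carbon; closure at the internal carbon would be a further leak. A change of promoter alone (catalytic BF3·OEt2 in CH2Cl2 at −78 °C) would be tried first. The fallback reverses the polarity of the C4–C4a bond formation; it sets out from 9 and 10 and comes back to the route at 12. Compound 10 is iodinated ortho to its hydroxyl (NIS, CH2Cl2, −40 °C; the 4-iodo isomer is removed) to give 3,5-bis(benzyloxy)-2-iodophenol F1. Mitsunobu coupling of F1 with 9 (PPh3, DIAD, toluene) should give, with the same inversion as in step 7, the iodoaryl threo ether F2. A nickel-catalysed reductive aryl iodide–epoxide coupling under iodide co-catalysis (NiCl2·glyme, 4,4'-di-tert-butyl-2,2'-bipyridine, NaI, Et3N·HCl, Zn, DMPU, rt) then opens the oxirane at its terminal carbon to the iodohydrin F3, which is not isolated, and joins that carbon to the iodine-bearing ring carbon to give 12. This organonickel pathway involves neither a cation at C2 nor a free aryl anion, so the aryl ester should be tolerated.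

Second, step 6. Epoxidation of a monosubstituted alkene is slow, discrimination between the enantiomers of 8 may be incomplete, and the titanium species may open the product on long exposure. The fallback moves the resolution to the terminal-epoxide stage; it sets out from 8 and comes back at 11. Vanadium-directed epoxidation of racemic 8 (VO(acac)2, t-BuOOH, CH2Cl2, 0 °C) should favour the erythro epoxy alcohol, formed as 9 together with its enantiomer F4 (the minor threo pair is removed by chromatography). Mitsunobu coupling with 10 as in step 7 gives 11 together with its enantiomer F5. Jacobsen hydrolytic kinetic resolution (salen–Co(III)OAc, 0.55 equiv H2O, THF, rt) then hydrolyses the (S)-oxirane of F5 to the (1S,2S)-diol F6 and leaves 11, which is separated from the diol. The (S,S)-catalyst is expected on the empirical model for terminal epoxides; this would be confirmed on the racemate.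

Third, step 2. Regiocontrol may be incomplete, with cleavage of a flanking benzyl ether or of more than one ether giving phenol mixtures. The fallback differentiates O-4 by acidity; it sets out from 1 and comes back at 3. Alkylation of 1 with one equivalent of allyl bromide under weak base (NaHCO3, NaI, DMF, 40 °C) should take place at the most acidic hydroxyl, para to the formyl group, to give 4-(allyloxy)-3,5-dihydroxybenzaldehyde F7. Benzylation of the two remaining phenols (BnBr, K2CO3, DMF) gives 4-(allyloxy)-3,5-bis(benzyloxy)benzaldehyde F8. Palladium-catalysed deallylation (cat. Pd(PPh3)4, K2CO3, MeOH, rt) then gives 3.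

Further compounds
F1 | step 8 | 3,5-bis(benzyloxy)-2-iodophenol | Oc1cc(OCc2ccccc2)cc(OCc2ccccc2)c1I
F2 | step 8 | 2,6-bis(benzyloxy)-4-{(R)-[3,5-bis(benzyloxy)-2-iodophenoxy][(R)-oxiran-2-yl]methyl}phenyl 3,4,5-tris(benzyloxy)benzoate | O=C(Oc1c(OCc2ccccc2)cc([C@H]([C@H]3CO3)Oc3cc(OCc4ccccc4)cc(OCc4ccccc4)c3I)cc1OCc2ccccc2)c1cc(OCc2ccccc2)c(OCc2ccccc2)c(OCc2ccccc2)c1
F3 | step 8 | 2,6-bis(benzyloxy)-4-[(1R,2S)-1-[3,5-bis(benzyloxy)-2-iodophenoxy]-2-hydroxy-3-iodopropyl]phenyl 3,4,5-tris(benzyloxy)benzoate (iodohydrin, not isolated) | O=C(Oc1c(OCc2ccccc2)cc([C@H]([C@H](O)CI)Oc3cc(OCc4ccccc4)cc(OCc4ccccc4)c3I)cc1OCc2ccccc2)c1cc(OCc2ccccc2)c(OCc2ccccc2)c(OCc2ccccc2)c1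
F4 | step 6 | 2,6-bis(benzyloxy)-4-{(R)-hydroxy[(S)-oxiran-2-yl]methyl}phenyl 3,4,5-tris(benzyloxy)benzoate (enantiomer of 9, formed with 9 as the racemate) | O=C(Oc1c(OCc2ccccc2)cc([C@H]([C@@H]3CO3)O)cc1OCc2ccccc2)c1cc(OCc2ccccc2)c(OCc2ccccc2)c(OCc2ccccc2)c1
F5 | step 6 | 2,6-bis(benzyloxy)-4-{(S)-[3,5-bis(benzyloxy)phenoxy][(S)-oxiran-2-yl]methyl}phenyl 3,4,5-tris(benzyloxy)benzoate (enantiomer of 11, formed with 11 as the racemate) | O=C(Oc1c(OCc2ccccc2)cc([C@@H]([C@@H]3CO3)Oc3cc(OCc4ccccc4)cc(OCc4ccccc4)c3)cc1OCc2ccccc2)c1cc(OCc2ccccc2)c(OCc2ccccc2)c(OCc2ccccc2)c1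
F6 | step 6 | 2,6-bis(benzyloxy)-4-[(1S,2S)-1-[3,5-bis(benzyloxy)phenoxy]-2,3-dihydroxypropyl]phenyl 3,4,5-tris(benzyloxy)benzoate | O=C(Oc1c(OCc2ccccc2)cc([C@@H]([C@@H](O)CO)Oc3cc(OCc4ccccc4)cc(OCc4ccccc4)c3)cc1OCc2ccccc2)c1cc(OCc2ccccc2)c(OCc2ccccc2)c(OCc2ccccc2)c1
F7 | step 2 | 4-(allyloxy)-3,5-dihydroxybenzaldehyde | O=Cc1cc(O)c(OCC=C)c(O)c1
F8 | step 2 | 4-(allyloxy)-3,5-bis(benzyloxy)benzaldehyde | O=Cc1cc(OCc2ccccc2)c(OCC=C)c(OCc2ccccc2)c1
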